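**Retrosynthetic overview**
1. The C1–O angelate is cut last. C9–H is traced back to C9–Br. The side chain is cut at C7–C11 into an α-bromodienone and a 2-stannylacrylate, and C11 is set by hydrogenation of the resulting acrylate.
2. Feature the plan rests on: ring B (C5–C10) is a cyclohexa-2,5-dienone whose only sp3 atom, C5, lies para to C8=O and bears the C14 methyl and ring A carbon C4. Ring B is therefore a dearomatised para-cresol, alkylated at its para carbon by the end of the chain C10–C1–C2–C3–C4 that hangs from the meta carbon C10.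
3. Cutting C4–C5 opens ring A and re-aromatises ring B. This gives a 2,6-dibromophenol with a silyl ether at C1 and an (R)-mesylate at C4.
4. The chain is cut at C10–C1 into the aryllithium from 3-bromo-4-methylphenol and (R)-γ-valerolactone, which brings C4. C1 comes from an oxazaborolidine reduction.
5. Ring order: ring B is bought as the arene. Ring A is closed in step 10, which also turns ring B into the dienone.

Key step: step 10

Remark: eremophilane numbering is used (ring A = C1–C5 and C10, ring B = C5–C10, C14 on C5, C15 on C4, side chain C11–C13). The ligand antipode in step 13 is assigned by analogy with itaconates and dehydroamino esters, and both antipodes are sold.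

**Step 1**
Reactants: 1 3-bromo-4-methylphenol
Product: 2 4-(benzyloxy)-2-bromo-1-methylbenzene
Conditions: BnBr, K2CO3, acetone, reflux
Reagents that add atoms: benzyl bromide, BrCc1ccccc1
Why: Williamson ether synthesis masks the acidic OH for the organolithium step with a group that later leaves under neutral hydrogenolysis.

**Step 2**
Reactants: 2 4-(benzyloxy)-2-bromo-1-methylbenzene; 3 (R)-γ-valerolactone [(5R)-5-methyloxolan-2-one]
Product: 5 (4R)-1-[5-(benzyloxy)-2-methylphenyl]-4-hydroxypentan-1-one, via aryllithium 4 (not isolated)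
Conditions: n-BuLi, THF, −78 °C; cannulated into 3, THF, −78 °C; aq NH4Cl at −78 °C
Reagents that add atoms: none
Why: Bromine–lithium exchange followed by nucleophilic acyl substitution on the lactone forms C10–C1, a second addition being held back by the persistent lithium hemiketal at −78 °C, by inverse addition and by the ortho methyl group, while the C4 centre of 3 is not involved.

**Step 3**
Reactants: 5 (4R)-1-[5-(benzyloxy)-2-methylphenyl]-4-hydroxypentan-1-one
Product: 6 (2R)-5-[5-(benzyloxy)-2-methylphenyl]-5-oxopentan-2-yl acetate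
Conditions: Ac2O, pyridine, DMAP (cat.), CH2Cl2, 0 °C to rt
Reagents that add atoms: acetic anhydride, CC(=O)OC(C)=O
Why: DMAP-catalysed acetylation parks the C4 oxygen as an ester, because a free C1 carbinol beside a C4 sulfonate would close to the 2,5-disubstituted tetrahydrofuran, so the sulfonate is introduced only after C1–O is silylated.

**Step 4**
Reactants: 6 (2R)-5-[5-(benzyloxy)-2-methylphenyl]-5-oxopentan-2-yl acetate
Product: 7 (2R,5R)-5-[5-(benzyloxy)-2-methylphenyl]-5-hydroxypentan-2-yl acetate
Conditions: (S)-Me-CBS oxazaborolidine (15 mol%), BH3·SMe2, THF, −20 °C; MeOH quench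
Reagents that add atoms: none
Why: Corey–Bakshi–Shibata reduction with the aryl group as the large substituent should set 1R under catalyst control (the sense in which the (S)-catalyst gives (R)-1-arylalkanols), the acetate and benzyl ether being inert to borane at this temperature and any C1 epimer being a separable diastereomer.

**Step 5**
Reactants: 7 (2R,5R)-5-[5-(benzyloxy)-2-methylphenyl]-5-hydroxypentan-2-yl acetate
Product: 8 (2R,5R)-5-[5-(benzyloxy)-2-methylphenyl]-5-(tert-butyldimethylsilyloxy)pentan-2-yl acetate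
Conditions: TBSOTf, 2,6-lutidine, CH2Cl2, 0 °C
Reagents that add atoms: tert-butyldimethylsilyl triflate, CC(C)(C)[Si](C)(C)OS(=O)(=O)C(F)(F)F
Why: O-silylation with the reactive silyl triflate covers the hindered benzylic hydroxyl without touching the C1–O bond and makes this oxygen a poor internal nucleophile.

**Step 6**
Reactants: 8 (2R,5R)-5-[5-(benzyloxy)-2-methylphenyl]-5-(tert-butyldimethylsilyloxy)pentan-2-yl acetate
Product: 9 (2R,5R)-5-[5-(benzyloxy)-2-methylphenyl]-5-(tert-butyldimethylsilyloxy)pentan-2-ol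
Conditions: K2CO3 (cat.), MeOH, rt
Reagents that add atoms: none
Why: Base-catalysed transesterification removes only the acetate, since alkyl silyl ethers and benzyl ethers are stable to carbonate in methanol.

**Step 7**
Reactants: 9 (2R,5R)-5-[5-(benzyloxy)-2-methylphenyl]-5-(tert-butyldimethylsilyloxy)pentan-2-ol
Product: 10 (2R,5R)-5-[5-(benzyloxy)-2-methylphenyl]-5-(tert-butyldimethylsilyloxy)pentan-2-yl methanesulfonate
Conditions: MsCl, Et3N, CH2Cl2, 0 °C
Reagents that add atoms: methanesulfonyl chloride, CS(=O)(=O)Cl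
Why: Sulfonylation takes place at oxygen, so the C4–O bond and the 4R configuration are kept.

**Step 8**
Reactants: 10 (2R,5R)-5-[5-(benzyloxy)-2-methylphenyl]-5-(tert-butyldimethylsilyloxy)pentan-2-yl methanesulfonate
Product: 11 (2R,5R)-5-(tert-butyldimethylsilyloxy)-5-(5-hydroxy-2-methylphenyl)pentan-2-yl methanesulfonate
Conditions: H2 (1 atm), 10% Pd/C, EtOAc, rt
Reagents that add atoms: none
Why: Catalytic hydrogenolysis cleaves the aryl benzyl ether quickly under neutral conditions, and in ethyl acetate the hindered benzylic silyl ether and the alkyl mesylate should persist.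

**Step 9**
Reactants: 11 (2R,5R)-5-(tert-butyldimethylsilyloxy)-5-(5-hydroxy-2-methylphenyl)pentan-2-yl methanesulfonate
Product: 12 2,6-dibromo-4-methyl-3-[(1R,4R)-1-(tert-butyldimethylsilyloxy)-4-(methylsulfonyloxy)pentyl]phenol
Conditions: NBS (2.05 equiv), MeCN, 0 °C to rt, dark
Reagents that add atoms: N-bromosuccinimide, O=C1CCC(=O)N1Br
Why: Electrophilic aromatic bromination of a phenol whose para carbon is blocked by methyl takes both ortho carbons (C7, then the more crowded C9), and NBS releases no HBr that could attack the silyl ether.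

**Step 10**
Reactants: 12 2,6-dibromo-4-methyl-3-[(1R,4R)-1-(tert-butyldimethylsilyloxy)-4-(methylsulfonyloxy)pentyl]phenol
Product: 14 (4aS,5S,8R)-1,3-dibromo-8-(tert-butyldimethylsilyloxy)-4a,5-dimethyl-5,6,7,8-tetrahydronaphthalen-2(4aH)-one, via cesium phenoxide 13 (not isolated)
Conditions: Cs2CO3 (1.5 equiv), MeCN (0.005 M), 70 °C
Reagents that add atoms: none
Why: Carbonate fully deprotonates the acidic dibromophenol, and the ambident phenoxide 13 displaces the C4 mesylate in an internal SN2 reaction through its para carbon C5, so C4–C5 forms while ring B is left as the cross-conjugated dienone, which cannot return to a phenol because C5 is quaternary. The closest known reaction type is the base-induced aryl-participation (Ar2-6) cyclisation of phenolic sulfonates and halides to fused or spiro cyclohexadienones, which has also been run on secondary sulfonates. Ring A closes in the 6-exo-tet mode, with C4 held over the π face at C5 in a chair-like array and the leaving oxygen outside the new ring and anti to C5. C4 is set by inversion of the (4R)-mesylate to 4S. C5 is set by the choice of arene face: allylic 1,3-strain with the C9 bromine holds C1–H in the ring plane, which puts C2 on one face and the silyloxy group on the other, and on that same face the C4 methyl is pseudo-equatorial, so both resident centres call for 5S (C14 cis to C15 and to the C1 oxygen). The step needs para over ortho C-alkylation, substitution over elimination and internal over external reaction, which are secured in turn by the C9 bromine (the rival six-membered closure would build a crowded C–Br quaternary centre in a less stable linear dienone), by the geometric inability of the phenoxide oxygen to reach C4, by the low basicity of the dibromophenoxide, and by high dilution.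

**Step 11**
Reactants: 15 methyl propiolate
Product: 16 methyl 2-(tributylstannyl)prop-2-enoate
Conditions: Bu3SnH, Pd(PPh3)4 (1 mol%), THF, 0 °C to rt
Reagents that add atoms: tributyltin hydride, CCCC[SnH](CCCC)CCCC
Why: Palladium-catalysed syn-hydrostannation of an alkynoate places tin on the carbon α to the ester, giving the geminal stannylacrylate.

**Step 12**
Reactants: 14 (4aS,5S,8R)-1,3-dibromo-8-(tert-butyldimethylsilyloxy)-4a,5-dimethyl-5,6,7,8-tetrahydronaphthalen-2(4aH)-one; 16 methyl 2-(tributylstannyl)prop-2-enoate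
Product: 17 methyl 2-[(5R,8S,8aS)-4-bromo-5-(tert-butyldimethylsilyloxy)-8,8a-dimethyl-3-oxo-3,5,6,7,8,8a-hexahydronaphthalen-2-yl]prop-2-enoate (C7 coupled, C9–Br kept)
Conditions: 16 (1.05 equiv), Pd(PPh3)4 (5 mol%), CuI (30 mol%), DMF, 45 °C
Reagents that add atoms: none
Why: In this Stille coupling, oxidative addition of zerovalent palladium should prefer C7–Br on the trisubstituted C6=C7 alkene over C9–Br on the tetrasubstituted alkene shielded by C1 and its silyloxy group, while CuI speeds up transfer of the hindered α-stannylacrylate and suppresses cine substitution.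

**Step 13**
Reactants: 17 methyl 2-[(5R,8S,8aS)-4-bromo-5-(tert-butyldimethylsilyloxy)-8,8a-dimethyl-3-oxo-3,5,6,7,8,8a-hexahydronaphthalen-2-yl]prop-2-enoate
Product: 18 methyl (2S)-2-[(5R,8S,8aS)-4-bromo-5-(tert-butyldimethylsilyloxy)-8,8a-dimethyl-3-oxo-3,5,6,7,8,8a-hexahydronaphthalen-2-yl]propanoate
Conditions: [Rh(cod)((R,R)-Me-DuPhos)]BF4 (2 mol%), H2 (5 bar), MeOH, rt
Reagents that add atoms: none
Why: In this chelate-directed asymmetric hydrogenation, C11=C13 and the C8 carbonyl oxygen can bind rhodium as a five-membered chelate (the 2-methylene-1,4-dicarbonyl motif of itaconates), so only this 1,1-disubstituted alkene should be reduced (C6=C7 and the brominated C9=C10 cannot bind in this way), and the (R,R) ligand, which leads to (S)-2-methylsuccinates, should set 11S under reagent control.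

**Step 14**
Reactants: 18 methyl (2S)-2-[(5R,8S,8aS)-4-bromo-5-(tert-butyldimethylsilyloxy)-8,8a-dimethyl-3-oxo-3,5,6,7,8,8a-hexahydronaphthalen-2-yl]propanoate
Product: 19 methyl (2S)-2-[(5R,8S,8aS)-5-(tert-butyldimethylsilyloxy)-8,8a-dimethyl-3-oxo-3,5,6,7,8,8a-hexahydronaphthalen-2-yl]propanoate
Conditions: Pd(OAc)2 (10 mol%), PPh3 (40 mol%), HCO2H/Et3N (1:1, 3 equiv), DMF, 60 °C
Reagents that add atoms: none
Why: Palladium-catalysed formate hydrogenolysis of the vinylic C9–Br bond (oxidative addition, decarboxylation of the palladium formate, C–H reductive elimination) replaces bromine by hydrogen without electron transfer to the dienone, which is why it is preferred to dissolving zinc, and the equimolar acid–amine buffer leaves no free base to epimerise C11.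

**Step 15**
Reactants: 19 methyl (2S)-2-[(5R,8S,8aS)-5-(tert-butyldimethylsilyloxy)-8,8a-dimethyl-3-oxo-3,5,6,7,8,8a-hexahydronaphthalen-2-yl]propanoate
Product: 20 methyl (2S)-2-[(5R,8S,8aS)-5-hydroxy-8,8a-dimethyl-3-oxo-3,5,6,7,8,8a-hexahydronaphthalen-2-yl]propanoate
Conditions: HF·pyridine, THF, 0 °C to rt
Reagents that add atoms: none
Why: Fluoride-driven Si–O cleavage in a weakly acidic medium frees the C1 hydroxyl with the C1–O bond intact (1R kept) and avoids both the base that could epimerise C11 and the strong acid that a dienone–phenol rearrangement needs.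

**Step 16**
Reactants: 21 angelic acid [(2Z)-2-methylbut-2-enoic acid]
Product: 22 (2Z)-2-methylbut-2-enoic 2,4,6-trichlorobenzoic anhydride
Conditions: 2,4,6-trichlorobenzoyl chloride, Et3N (1.0 equiv), toluene, rt; filtration
Reagents that add atoms: 2,4,6-trichlorobenzoyl chloride, O=C(Cl)c1c(Cl)cc(Cl)cc1Cl
Why: Yamaguchi-type mixed anhydride formation activates angelic acid under conditions that leave the Z double bond untouched.

**Step 17**
Reactants: 20 methyl (2S)-2-[(5R,8S,8aS)-5-hydroxy-8,8a-dimethyl-3-oxo-3,5,6,7,8,8a-hexahydronaphthalen-2-yl]propanoate; 22 (2Z)-2-methylbut-2-enoic 2,4,6-trichlorobenzoic anhydride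
Product: 23 (1R,4S,4aS)-6-[(2S)-1-methoxy-1-oxopropan-2-yl]-4,4a-dimethyl-7-oxo-1,2,3,4,4a,7-hexahydronaphthalen-1-yl (2Z)-2-methylbut-2-enoate (CNP0166395.1)
Conditions: 22 (3 equiv), toluene, 80 °C, no nucleophilic catalyst
Reagents that add atoms: none
Why: Acyl transfer from the mixed anhydride, whose aroyl carbonyl is shielded by two ortho chlorines, esterifies the axial C1 hydroxyl at the angeloyl carbonyl with retention at C1, and leaving out catalysts such as DMAP closes the addition–elimination path by which angelates turn into tiglates.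

**Compound list**
1 | 3-bromo-4-methylphenol | Cc1ccc(O)cc1Br | starting material
2 | 4-(benzyloxy)-2-bromo-1-methylbenzene | Cc1ccc(OCc2ccccc2)cc1Br | intermediate
3 | (R)-γ-valerolactone | C[C@@H]1CCC(=O)O1 | starting material
4 | [5-(benzyloxy)-2-methylphenyl]lithium | Cc1ccc(OCc2ccccc2)cc1[Li] | intermediate
5 | (4R)-1-[5-(benzyloxy)-2-methylphenyl]-4-hydroxypentan-1-one | C[C@@H](O)CCC(=O)c1cc(OCc2ccccc2)ccc1C | intermediate
6 | (2R)-5-[5-(benzyloxy)-2-methylphenyl]-5-oxopentan-2-yl acetate | C[C@@H](OC(C)=O)CCC(=O)c1cc(OCc2ccccc2)ccc1C | intermediate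
7 | (2R,5R)-5-[5-(benzyloxy)-2-methylphenyl]-5-hydroxypentan-2-yl acetate | C[C@@H](OC(C)=O)CC[C@@H](O)c1cc(OCc2ccccc2)ccc1C | intermediate
8 | (2R,5R)-5-[5-(benzyloxy)-2-methylphenyl]-5-(tert-butyldimethylsilyloxy)pentan-2-yl acetate | C[C@@H](OC(C)=O)CC[C@@H](O[Si](C)(C)C(C)(C)C)c1cc(OCc2ccccc2)ccc1C | intermediate
9 | (2R,5R)-5-[5-(benzyloxy)-2-methylphenyl]-5-(tert-butyldimethylsilyloxy)pentan-2-ol | C[C@@H](O)CC[C@@H](O[Si](C)(C)C(C)(C)C)c1cc(OCc2ccccc2)ccc1C | intermediate
10 | (2R,5R)-5-[5-(benzyloxy)-2-methylphenyl]-5-(tert-butyldimethylsilyloxy)pentan-2-yl methanesulfonate | C[C@@H](OS(C)(=O)=O)CC[C@@H](O[Si](C)(C)C(C)(C)C)c1cc(OCc2ccccc2)ccc1C | intermediate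
11 | (2R,5R)-5-(tert-butyldimethylsilyloxy)-5-(5-hydroxy-2-methylphenyl)pentan-2-yl methanesulfonate | C[C@@H](OS(C)(=O)=O)CC[C@@H](O[Si](C)(C)C(C)(C)C)c1cc(O)ccc1C | intermediate
12 | 2,6-dibromo-4-methyl-3-[(1R,4R)-1-(tert-butyldimethylsilyloxy)-4-(methylsulfonyloxy)pentyl]phenol | Cc1cc(Br)c(O)c(Br)c1[C@H](O[Si](C)(C)C(C)(C)C)CC[C@@H](C)OS(C)(=O)=O | intermediate
13 | cesium phenoxide of 12 | Cc1cc(Br)c([O-])c(Br)c1[C@H](O[Si](C)(C)C(C)(C)C)CC[C@@H](C)OS(C)(=O)=O.[Cs+] | intermediate
14 | (4aS,5S,8R)-1,3-dibromo-8-(tert-butyldimethylsilyloxy)-4a,5-dimethyl-5,6,7,8-tetrahydronaphthalen-2(4aH)-one | C[C@H]1CC[C@@H](O[Si](C)(C)C(C)(C)C)C2=C(Br)C(=O)C(Br)=C[C@]12C | intermediate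
15 | methyl propiolate | C#CC(=O)OC | starting material
16 | methyl 2-(tributylstannyl)prop-2-enoate | C=C(C(=O)OC)[Sn](CCCC)(CCCC)CCCC | intermediate
17 | methyl 2-[(5R,8S,8aS)-4-bromo-5-(tert-butyldimethylsilyloxy)-8,8a-dimethyl-3-oxo-3,5,6,7,8,8a-hexahydronaphthalen-2-yl]prop-2-enoate | C[C@H]1CC[C@@H](O[Si](C)(C)C(C)(C)C)C2=C(Br)C(=O)C(C(=C)C(=O)OC)=C[C@]12C | intermediate
18 | methyl (2S)-2-[(5R,8S,8aS)-4-bromo-5-(tert-butyldimethylsilyloxy)-8,8a-dimethyl-3-oxo-3,5,6,7,8,8a-hexahydronaphthalen-2-yl]propanoate | C[C@H]1CC[C@@H](O[Si](C)(C)C(C)(C)C)C2=C(Br)C(=O)C([C@H](C)C(=O)OC)=C[C@]12C | intermediate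
19 | methyl (2S)-2-[(5R,8S,8aS)-5-(tert-butyldimethylsilyloxy)-8,8a-dimethyl-3-oxo-3,5,6,7,8,8a-hexahydronaphthalen-2-yl]propanoate | C[C@H]1CC[C@@H](O[Si](C)(C)C(C)(C)C)C2=CC(=O)C([C@H](C)C(=O)OC)=C[C@]12C | intermediate
20 | methyl (2S)-2-[(5R,8S,8aS)-5-hydroxy-8,8a-dimethyl-3-oxo-3,5,6,7,8,8a-hexahydronaphthalen-2-yl]propanoate | C[C@H]1CC[C@@H](O)C2=CC(=O)C([C@H](C)C(=O)OC)=C[C@]12C | intermediate
21 | angelic acid | C/C=C(/C)C(=O)O | starting material
22 | (2Z)-2-methylbut-2-enoic 2,4,6-trichlorobenzoic anhydride | C/C=C(/C)C(=O)OC(=O)c1c(Cl)cc(Cl)cc1Cl | intermediate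
23 | (1R,4S,4aS)-6-[(2S)-1-methoxy-1-oxopropan-2-yl]-4,4a-dimethyl-7-oxo-1,2,3,4,4a,7-hexahydronaphthalen-1-yl (2Z)-2-methylbut-2-enoate | C/C=C(/C)C(=O)O[C@@H]1CC[C@H](C)[C@@]2(C)C=C([C@H](C)C(=O)OC)C(=O)C=C12 | target

**Step count**
Total step count: 17.
Longest linear sequence: 15 steps, from 1 to 23 through steps 1–10, 12–15 and 17. Steps 11 and 16 are side branches.

**Steps most likely to fail**

**Step 10.**
- What may go wrong: the dibromophenoxide is a weak carbon nucleophile. E2 loss of the secondary sulfonate, intermolecular O-alkylation, or participation of the C1 silyl ether oxygen through a five-membered oxonium ion may therefore outrun C4–C5 bond formation.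
- Fallback: it sets out from 9 and replaces sulfonate displacement in basic medium by dehydrative activation of the alcohol without external base.
- Hydrogenolysis of 9 (H2, Pd/C, EtOAc) should give 3-[(1R,4R)-1-(tert-butyldimethylsilyloxy)-4-hydroxypentyl]-4-methylphenol F1.
- NBS (2.05 equiv, MeCN) should then give 2,6-dibromo-3-[(1R,4R)-1-(tert-butyldimethylsilyloxy)-4-hydroxypentyl]-4-methylphenol F2.
- Under Mitsunobu conditions (PPh3, DIAD, toluene, 0.005 M, 0 °C to rt) the acidic phenol protonates the betaine and C4–OH becomes an alkoxyphosphonium leaving group at low temperature. The ion-paired phenoxide, whose oxygen cannot reach C4, should close through C5 with the same inversion.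
- The fallback comes back to the route at 14.

**Step 13.**
- What may go wrong: discrimination between the two faces of C11=C13 may be poor. The C6=C7–C11=C13 diene may also bind rhodium as a whole, which would slow the catalyst or lead to 1,4-addition of hydrogen.
- Fallback: it sets out from 17 and switches to carboxylate-directed hydrogenation, the mode established for 2-arylacrylic acids.
- Me3SnOH (1,2-dichloroethane, 70 °C) should give 2-[(5R,8S,8aS)-4-bromo-5-(tert-butyldimethylsilyloxy)-8,8a-dimethyl-3-oxo-3,5,6,7,8,8a-hexahydronaphthalen-2-yl]prop-2-enoic acid F3.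
- Ru(OAc)2[(S)-BINAP] with H2 (100 bar, MeOH, rt) should give (2S)-2-[(5R,8S,8aS)-4-bromo-5-(tert-butyldimethylsilyloxy)-8,8a-dimethyl-3-oxo-3,5,6,7,8,8a-hexahydronaphthalen-2-yl]propanoic acid F4.
- Trimethylsilyldiazomethane (toluene–MeOH, 0 °C) re-forms the methyl ester.
- The fallback comes back to the route at 18.

**Step 12.**
- What may go wrong: the steric bias between the two C–Br bonds may be too small, leading to coupling at C9 or at both carbons.
- Fallback: it sets out from 11 and differentiates the two positions by the halogen instead of by crowding.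
- NIS (1.0 equiv, MeCN, 0 °C) should iodinate the less hindered ortho carbon C7 to give 2-iodo-4-methyl-5-[(1R,4R)-1-(tert-butyldimethylsilyloxy)-4-(methylsulfonyloxy)pentyl]phenol F5.
- NBS (1.0 equiv) should then fill C9 to give 2-bromo-6-iodo-4-methyl-3-[(1R,4R)-1-(tert-butyldimethylsilyloxy)-4-(methylsulfonyloxy)pentyl]phenol F6.
- Cs2CO3 under the conditions of step 10 should lead through the cesium phenoxide of this phenol F7 to (4aS,5S,8R)-1-bromo-3-iodo-8-(tert-butyldimethylsilyloxy)-4a,5-dimethyl-5,6,7,8-tetrahydronaphthalen-2(4aH)-one F8.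
- Stille coupling with 16 (Pd(PPh3)4, CuI, DMF, rt) should take place at the far more reactive C–I bond only.
- The fallback comes back to the route at 17.

**Further compounds**
F1 | step 10 | 3-[(1R,4R)-1-(tert-butyldimethylsilyloxy)-4-hydroxypentyl]-4-methylphenol | C[C@@H](O)CC[C@@H](O[Si](C)(C)C(C)(C)C)c1cc(O)ccc1C
F2 | step 10 | 2,6-dibromo-3-[(1R,4R)-1-(tert-butyldimethylsilyloxy)-4-hydroxypentyl]-4-methylphenol | Cc1cc(Br)c(O)c(Br)c1[C@H](O[Si](C)(C)C(C)(C)C)CC[C@@H](C)O
F3 | step 13 | 2-[(5R,8S,8aS)-4-bromo-5-(tert-butyldimethylsilyloxy)-8,8a-dimethyl-3-oxo-3,5,6,7,8,8a-hexahydronaphthalen-2-yl]prop-2-enoic acid | C[C@H]1CC[C@@H](O[Si](C)(C)C(C)(C)C)C2=C(Br)C(=O)C(C(=C)C(=O)O)=C[C@]12C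
F4 | step 13 | (2S)-2-[(5R,8S,8aS)-4-bromo-5-(tert-butyldimethylsilyloxy)-8,8a-dimethyl-3-oxo-3,5,6,7,8,8a-hexahydronaphthalen-2-yl]propanoic acid | C[C@H]1CC[C@@H](O[Si](C)(C)C(C)(C)C)C2=C(Br)C(=O)C([C@H](C)C(=O)O)=C[C@]12C
F5 | step 12 | 2-iodo-4-methyl-5-[(1R,4R)-1-(tert-butyldimethylsilyloxy)-4-(methylsulfonyloxy)pentyl]phenol | Cc1cc(I)c(O)cc1[C@H](O[Si](C)(C)C(C)(C)C)CC[C@@H](C)OS(C)(=O)=O
F6 | step 12 | 2-bromo-6-iodo-4-methyl-3-[(1R,4R)-1-(tert-butyldimethylsilyloxy)-4-(methylsulfonyloxy)pentyl]phenol | Cc1cc(I)c(O)c(Br)c1[C@H](O[Si](C)(C)C(C)(C)C)CC[C@@H](C)OS(C)(=O)=O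
F7 | step 12 | cesium phenoxide of F6 | Cc1cc(I)c([O-])c(Br)c1[C@H](O[Si](C)(C)C(C)(C)C)CC[C@@H](C)OS(C)(=O)=O.[Cs+]
F8 | step 12 | (4aS,5S,8R)-1-bromo-3-iodo-8-(tert-butyldimethylsilyloxy)-4a,5-dimethyl-5,6,7,8-tetrahydronaphthalen-2(4aH)-one | C[C@H]1CC[C@@H](O[Si](C)(C)C(C)(C)C)C2=C(Br)C(=O)C(I)=C[C@]12C
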